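**Strategy**

Ring numbering: C1 (angelate), C3 (methyl), C4 (hydroxyl), C6 (side chain). The cyclohexane is closed at C3–C4. Because the C1 oxygen and C4 stand 1,4 on the ring, they are first tied as a cis-γ-butyrolactone carrying an allyl group on C1. A titanium-mediated Kulinkovich-type hydroxycyclopropanation then joins the internal alkene carbon (C3) to the lactone carbonyl (C4): one operation closes the carbocycle, frees the C1 hydroxyl for the angelate and stores the C3 methyl as a cyclopropane CH2. Base opens the cyclopropanol to the 2-methylcyclohexanone; C3 equilibrates to equatorial and a late bulky hydride sets the axial C4 hydroxyl.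

Key step: step 7

Remark on numbering: ring atoms C1 (angelate), C2, C3 (methyl), C4 (hydroxyl), C5, C6 (side chain); side chain C7 (methyl), C8, C9 (acetate), C10=C11.

Assumption: cyclopropanol 12 may form as either face isomer of the cis-fused cyclopropane; both give 13 in step 8. The SMILES of 12 shows the isomer with the cyclopropane CH2 on the face of the C1 hydroxyl.

**Route**

Step 1
Reactants: 1 methyl hydrogen (R)-3-methylglutarate
Product: 3 methyl (3R)-3,7-dimethyl-5-oxooct-6-enoate, via acid chloride 2 (not isolated)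
Conditions: (COCl)2, DMF (cat.), CH2Cl2, 0 °C to rt; then Me2C=CHMgBr, CuI (10 mol %), THF, −78 °C
Reagents that add atoms: (2-methylprop-1-en-1-yl)magnesium bromide, CC(C)=C[Mg]Br; oxalyl chloride, O=C(Cl)C(=O)Cl (chlorine of 2 only)
Why: Copper-catalysed acylation of the alkenyl Grignard reagent by the acid chloride at −78 °C should stop at the enone and leave the methyl ester and the C7 stereocentre (from the chiral pool) untouched.

Step 2
Reactants: 3 methyl (3R)-3,7-dimethyl-5-oxooct-6-enoate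
Product: 5 (4R,6R)-4-methyl-6-(2-methylprop-1-en-1-yl)oxan-2-one, via hydroxy ester 4 (not isolated)
Conditions: (S)-2-methyl-CBS-oxazaborolidine (20 mol %), catecholborane, toluene, −78 °C; aq. NaOH wash; then PPTS (cat.), toluene, 50 °C
Reagents that add atoms: none
Why: Corey–Bakshi–Shibata reduction in which the alkenyl group should act as the large substituent, so the (S)-catalyst delivers hydride to give the (R)-carbinol at C9 (reagent control); mild acid then lactonises the δ-hydroxy ester to the cis-4,6-disubstituted lactone.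

Step 3
Reactants: 5 (4R,6R)-4-methyl-6-(2-methylprop-1-en-1-yl)oxan-2-one
Product: 6 tert-butyl 2-[(3S,4R,6R)-4-methyl-6-(2-methylprop-1-en-1-yl)-2-oxooxan-3-yl]acetate
Conditions: LiN(i-Pr)2, THF, −78 °C; BrCH2CO2t-Bu, −78 to −40 °C
Reagents that add atoms: tert-butyl bromoacetate, CC(C)(C)OC(=O)CBr
Why: Alkylation of the lactone lithium enolate should occur anti to the neighbouring C7 methyl group on the half-chair, which sets C6 as S (trans-3,4, substrate control by the temporary lactone ring).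

Step 4
Reactants: 6 tert-butyl 2-[(3S,4R,6R)-4-methyl-6-(2-methylprop-1-en-1-yl)-2-oxooxan-3-yl]acetate
Product: 8 tert-butyl (3S,4R,6R)-6-[(tert-butyldimethylsilyl)oxy]-3-[methoxy(methyl)carbamoyl]-4,8-dimethylnon-7-enoate, via hydroxy amide 7 (not isolated)
Conditions: MeNH(OMe)·HCl, i-PrMgCl, THF, −20 °C; aq. NH4Cl work-up; then TBSCl, imidazole, DMF, rt
Reagents that add atoms: N,O-dimethylhydroxylamine hydrochloride, CNOC.Cl; tert-butyldimethylsilyl chloride, CC(C)(C)[Si](C)(C)Cl
Why: Weinreb aminolysis by the magnesium amide should open the lactone faster than it attacks the hindered tert-butyl ester, and silylation of the freed C9 hydroxyl blocks relactonisation.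

Step 5
Reactants: 8 tert-butyl (3S,4R,6R)-6-[(tert-butyldimethylsilyl)oxy]-3-[methoxy(methyl)carbamoyl]-4,8-dimethylnon-7-enoate
Product: 9 tert-butyl (3S,4R,6R)-6-[(tert-butyldimethylsilyl)oxy]-3-formyl-4,8-dimethylnon-7-enoate
Conditions: i-Bu2AlH, THF, −78 °C; aq. KNaC4H4O6
Reagents that add atoms: none
Why: Hydride reduction of a Weinreb amide stops at the chelated hemiaminal and should give the aldehyde on work-up, with the tert-butyl ester untouched at −78 °C.

Step 6
Reactants: 9 tert-butyl (3S,4R,6R)-6-[(tert-butyldimethylsilyl)oxy]-3-formyl-4,8-dimethylnon-7-enoate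
Product: 11 (4S,5R)-4-[(2R,4R)-4-[(tert-butyldimethylsilyl)oxy]-6-methylhept-5-en-2-yl]-5-(prop-2-en-1-yl)oxolan-2-one, via hydroxy tert-butyl ester 10 (not isolated)
Conditions: (+)-Ipc2B(allyl) (from (−)-α-pinene), Et2O, −78 °C; NaOH, H2O2, 0 °C to rt; then KOt-Bu (20 mol %), THF, 0 °C
Reagents that add atoms: (+)-B-allyldiisopinocampheylborane, C=CCB([C@H]1C[C@H]2C[C@@H]([C@@H]1C)C2(C)C)[C@H]1C[C@H]2C[C@@H]([C@@H]1C)C2(C)C
Why: Brown allylboration through a chair transition state should add allyl to the Re face of the aldehyde and set C1 as R under reagent control; the γ-alkoxide then closes onto the tert-butyl ester to give the cis-lactone.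

Step 7
Reactants: 11 (4S,5R)-4-[(2R,4R)-4-[(tert-butyldimethylsilyl)oxy]-6-methylhept-5-en-2-yl]-5-(prop-2-en-1-yl)oxolan-2-one
Product: 12 (1S,3S,4R,6R)-3-[(2R,4R)-4-[(tert-butyldimethylsilyl)oxy]-6-methylhept-5-en-2-yl]bicyclo[4.1.0]heptane-1,4-diol
Conditions: Ti(OiPr)4 (1.3 equiv), i-PrMgCl (2.6 equiv), Et2O, −50 °C to rt; aq. NH4Cl
Reagents that add atoms: none
Why: Ti(OiPr)4 and two equivalents of i-PrMgCl form the propene titanacyclopropane, which exchanges propene for the terminal alkene C3=CH2; the tethered titanacycle adds to the lactone carbonyl C4 (intramolecular nucleophilic acyl substitution), the tetrahedral titanate collapses with loss of the C1 alkoxide, and the β-titanio ketone closes onto C4 to the cyclopropanol, so the bonds C3–C4 and CH2–C4 form and the C1–O–C4 tether is cut in one operation. The closest known reaction is the Kulinkovich hydroxycyclopropanation in its ligand-exchange, intramolecular form, known for homoallyl esters and for ω-alkenyl esters, which give hydroxyalkyl cyclopropanols and bicyclo[n.1.0]alkan-1-ols. The six-membered ring closes by attack of C3 on the exocyclic C4=O (6-exo-trig with respect to the carbonyl) and the three-membered ring by 3-exo-trig attack of the titanium-bearing CH2 on the same carbon. The two new stereocentres C3 and C4 are cis by the constraint of the ring fusion; their sense relative to C1 and C6 is not needed, because step 8 turns C4 into a carbonyl carbon and leaves C3 epimerisable. The step needs the titanium reagent to take the terminal alkene and not the trisubstituted C10=C11 alkene, which does not undergo ligand exchange, and to acylate only at C4, which is secured by keeping the lactone as the only ester (C9 oxygen as silyl ether) and by the intramolecular delivery.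

Step 8
Reactants: 12 (1S,3S,4R,6R)-3-[(2R,4R)-4-[(tert-butyldimethylsilyl)oxy]-6-methylhept-5-en-2-yl]bicyclo[4.1.0]heptane-1,4-diol
Product: 13 (2S,4R,5S)-5-[(2R,4R)-4-[(tert-butyldimethylsilyl)oxy]-6-methylhept-5-en-2-yl]-4-hydroxy-2-methylcyclohexan-1-one
Conditions: KOH (20 mol %), MeOH, 0 °C to rt
Reagents that add atoms: none
Why: Base-induced cyclopropanol ring opening (homoenolate protonation) should cleave the C4–CH2 bond, which gives the primary carbanion, to unveil the C4 ketone and the C3 methyl group, and the same base equilibrates C3 to the equatorial (S) epimer.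

Step 9
Reactants: 13 (2S,4R,5S)-5-[(2R,4R)-4-[(tert-butyldimethylsilyl)oxy]-6-methylhept-5-en-2-yl]-4-hydroxy-2-methylcyclohexan-1-one
Product: 14 (1R,2S,5S)-2-[(2R,4R)-4-[(tert-butyldimethylsilyl)oxy]-6-methylhept-5-en-2-yl]-5-methyl-4-oxocyclohexyl (2Z)-2-methylbut-2-enoate
Conditions: angelic acid, 2,4,6-trichlorobenzoyl chloride, Et3N, toluene, rt; then 13, toluene, 80 °C
Reagents that add atoms: angelic acid, C/C=C(/C)C(=O)O
Why: Yamaguchi-type mixed-anhydride esterification without a nucleophilic catalyst should acylate the only free hydroxyl (C1) while keeping the Z geometry of the angeloyl group.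

Step 10
Reactants: 14 (1R,2S,5S)-2-[(2R,4R)-4-[(tert-butyldimethylsilyl)oxy]-6-methylhept-5-en-2-yl]-5-methyl-4-oxocyclohexyl (2Z)-2-methylbut-2-enoate
Product: 15 (1R,2S,5S)-2-[(2R,4R)-4-hydroxy-6-methylhept-5-en-2-yl]-5-methyl-4-oxocyclohexyl (2Z)-2-methylbut-2-enoate
Conditions: HF·pyridine, pyridine, THF, 0 °C to rt
Reagents that add atoms: none
Why: Buffered fluoride cleavage of the silyl ether should free the C9 allylic alcohol without ionising it and without touching the angelate or the ketone.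

Step 11
Reactants: 15 (1R,2S,5S)-2-[(2R,4R)-4-hydroxy-6-methylhept-5-en-2-yl]-5-methyl-4-oxocyclohexyl (2Z)-2-methylbut-2-enoate
Product: 16 (1R,2S,5S)-2-[(2R,4R)-4-(acetyloxy)-6-methylhept-5-en-2-yl]-5-methyl-4-oxocyclohexyl (2Z)-2-methylbut-2-enoate
Conditions: Ac2O, pyridine, DMAP (cat.), CH2Cl2, 0 °C to rt
Reagents that add atoms: acetic anhydride, CC(=O)OC(C)=O
Why: Standard acetylation of the only hydroxyl group present, with the C4 oxygen still held at the ketone level.

Step 12
Reactants: 16 (1R,2S,5S)-2-[(2R,4R)-4-(acetyloxy)-6-methylhept-5-en-2-yl]-5-methyl-4-oxocyclohexyl (2Z)-2-methylbut-2-enoate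
Product: 17 (1R,2S,4R,5S)-2-[(2R,4R)-4-(acetyloxy)-6-methylhept-5-en-2-yl]-4-hydroxy-5-methylcyclohexyl (2Z)-2-methylbut-2-enoate
Conditions: LiBH(s-Bu)3 (1.1 equiv), THF, −78 °C; aq. NH4Cl
Reagents that add atoms: none
Why: The bulky trialkylborohydride should attack the C4 carbonyl of the chair (C1, C3 and C6 substituents equatorial) from the equatorial direction, giving the axial (R) alcohol cis to the C3 methyl, and at −78 °C should spare the acetate and the hindered angelate.

**Compound list**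

1 | methyl hydrogen (R)-3-methylglutarate, (3R)-5-methoxy-3-methyl-5-oxopentanoic acid | COC(=O)C[C@H](C)CC(O)=O | starting material
2 | methyl (3S)-5-chloro-3-methyl-5-oxopentanoate (same spatial arrangement as 1; formed in the flask) | COC(=O)C[C@H](C)CC(Cl)=O | intermediate
3 | methyl (3R)-3,7-dimethyl-5-oxooct-6-enoate | COC(=O)C[C@H](C)CC(=O)C=C(C)C | intermediate
4 | methyl (3R,5R)-5-hydroxy-3,7-dimethyloct-6-enoate (formed in the flask) | COC(=O)C[C@H](C)C[C@H](C=C(C)C)O | intermediate
5 | (4R,6R)-4-methyl-6-(2-methylprop-1-en-1-yl)oxan-2-one | O=C1C[C@H](C)C[C@H](C=C(C)C)O1 | intermediate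
6 | tert-butyl 2-[(3S,4R,6R)-4-methyl-6-(2-methylprop-1-en-1-yl)-2-oxooxan-3-yl]acetate | CC(C)(C)OC(=O)C[C@H]1[C@H](C)C[C@H](C=C(C)C)OC1=O | intermediate
7 | tert-butyl (3S,4R,6R)-6-hydroxy-3-[methoxy(methyl)carbamoyl]-4,8-dimethylnon-7-enoate (formed in the flask) | CON(C)C(=O)[C@@H](CC(=O)OC(C)(C)C)[C@H](C)C[C@H](C=C(C)C)O | intermediate
8 | tert-butyl (3S,4R,6R)-6-[(tert-butyldimethylsilyl)oxy]-3-[methoxy(methyl)carbamoyl]-4,8-dimethylnon-7-enoate | CON(C)C(=O)[C@@H](CC(=O)OC(C)(C)C)[C@H](C)C[C@H](C=C(C)C)O[Si](C)(C)C(C)(C)C | intermediate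
9 | tert-butyl (3S,4R,6R)-6-[(tert-butyldimethylsilyl)oxy]-3-formyl-4,8-dimethylnon-7-enoate | O=C[C@@H](CC(=O)OC(C)(C)C)[C@H](C)C[C@H](C=C(C)C)O[Si](C)(C)C(C)(C)C | intermediate
10 | tert-butyl (3S,4R)-3-[(2R,4R)-4-[(tert-butyldimethylsilyl)oxy]-6-methylhept-5-en-2-yl]-4-hydroxyhept-6-enoate (formed in the flask) | C=CC[C@@H](O)[C@@H](CC(=O)OC(C)(C)C)[C@H](C)C[C@H](C=C(C)C)O[Si](C)(C)C(C)(C)C | intermediate
11 | (4S,5R)-4-[(2R,4R)-4-[(tert-butyldimethylsilyl)oxy]-6-methylhept-5-en-2-yl]-5-(prop-2-en-1-yl)oxolan-2-one | C=CC[C@H]1OC(=O)C[C@H]1[C@H](C)C[C@H](C=C(C)C)O[Si](C)(C)C(C)(C)C | intermediate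
12 | (1S,3S,4R,6R)-3-[(2R,4R)-4-[(tert-butyldimethylsilyl)oxy]-6-methylhept-5-en-2-yl]bicyclo[4.1.0]heptane-1,4-diol | O[C@@H]1C[C@@H]2C[C@]2(O)C[C@H]1[C@H](C)C[C@H](C=C(C)C)O[Si](C)(C)C(C)(C)C | intermediate
13 | (2S,4R,5S)-5-[(2R,4R)-4-[(tert-butyldimethylsilyl)oxy]-6-methylhept-5-en-2-yl]-4-hydroxy-2-methylcyclohexan-1-one | O[C@@H]1C[C@H](C)C(=O)C[C@H]1[C@H](C)C[C@H](C=C(C)C)O[Si](C)(C)C(C)(C)C | intermediate
14 | (1R,2S,5S)-2-[(2R,4R)-4-[(tert-butyldimethylsilyl)oxy]-6-methylhept-5-en-2-yl]-5-methyl-4-oxocyclohexyl (2Z)-2-methylbut-2-enoate | C/C=C(/C)C(=O)O[C@@H]1C[C@H](C)C(=O)C[C@H]1[C@H](C)C[C@H](C=C(C)C)O[Si](C)(C)C(C)(C)C | intermediate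
15 | (1R,2S,5S)-2-[(2R,4R)-4-hydroxy-6-methylhept-5-en-2-yl]-5-methyl-4-oxocyclohexyl (2Z)-2-methylbut-2-enoate | C/C=C(/C)C(=O)O[C@@H]1C[C@H](C)C(=O)C[C@H]1[C@H](C)C[C@H](C=C(C)C)O | intermediate
16 | (1R,2S,5S)-2-[(2R,4R)-4-(acetyloxy)-6-methylhept-5-en-2-yl]-5-methyl-4-oxocyclohexyl (2Z)-2-methylbut-2-enoate | C/C=C(/C)C(=O)O[C@@H]1C[C@H](C)C(=O)C[C@H]1[C@H](C)C[C@H](C=C(C)C)OC(C)=O | intermediate
17 | (1R,2S,4R,5S)-2-[(2R,4R)-4-(acetyloxy)-6-methylhept-5-en-2-yl]-4-hydroxy-5-methylcyclohexyl (2Z)-2-methylbut-2-enoate (CNP0237033.1) | C/C=C(/C)C(=O)O[C@@H]1C[C@H](C)[C@H](O)C[C@H]1[C@H](C)C[C@H](C=C(C)C)OC(C)=O | target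

**Step count and risks**

Total step count: 12. Longest linear sequence: 12 steps (from 1).

Steps most likely to fail:

Step 7. The bridged tetrahedral titanate needed for the intramolecular acyl substitution may form too slowly, so that intermolecular reaction or plain consumption of the low-valent titanium wins. The fallback uses known acyl radical chemistry and sets out from 11. LiOH in THF/H2O opens the lactone to the lithium hydroxy carboxylate F1. TESOTf and 2,6-lutidine in CH2Cl2 at −78 °C give the bis-silylated silyl ether and silyl ester F2. K2CO3 in MeOH/H2O cleaves only the silyl ester to the acid F3. (PhSe)2 and PBu3 in CH2Cl2 give the Se-phenyl selenoester F4. Bu3SnH and AIBN in benzene at 80 °C, then DBU, should effect 6-exo-trig acyl radical cyclisation onto the terminal alkene and equilibration at C3 to the silyl-protected ketone F5. PPTS in MeOH at 0 °C removes the triethylsilyl group selectively and returns to the route at 13.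

Step 6. The reagent has to override the Felkin–Anh preference of the α-branched aldehyde (mismatched pair), and the aldehyde may epimerise at C6 before it is consumed. The fallback sets out from 8. Allylmagnesium bromide in THF at −78 °C converts the Weinreb amide into the allyl ketone F6. LiBH(s-Bu)3 in THF at −78 °C reduces it under Felkin–Anh control, which for hydride addition favours the needed (R) configuration at C1, to the hydroxy ester 10. KOt-Bu then closes the lactone and returns to the route at 11.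

Step 9. Slow acylation of the hindered C1 hydroxyl may allow Z to E isomerisation of the activated angeloyl unit. The fallback sets out from 13. 2-[Bis(2,2,2-trifluoroethoxy)phosphoryl]propanoic acid, DCC and DMAP in CH2Cl2 give the phosphonopropanoate F7. KN(SiMe3)2 and 18-crown-6 in THF at −78 °C, then acetaldehyde (Still–Gennari olefination), should build the Z-trisubstituted enoate on the molecule and return to the route at 14.

**Further compounds**

F1 | step 7 | lithium (3S,4R)-3-[(2R,4R)-4-[(tert-butyldimethylsilyl)oxy]-6-methylhept-5-en-2-yl]-4-hydroxyhept-6-enoate | C=CC[C@@H](O)[C@@H](CC(=O)[O-])[C@H](C)C[C@H](C=C(C)C)O[Si](C)(C)C(C)(C)C.[Li+]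
F2 | step 7 | triethylsilyl (3S,4R)-3-[(2R,4R)-4-[(tert-butyldimethylsilyl)oxy]-6-methylhept-5-en-2-yl]-4-[(triethylsilyl)oxy]hept-6-enoate | C=CC[C@@H](O[Si](CC)(CC)CC)[C@@H](CC(=O)O[Si](CC)(CC)CC)[C@H](C)C[C@H](C=C(C)C)O[Si](C)(C)C(C)(C)C
F3 | step 7 | (3S,4R)-3-[(2R,4R)-4-[(tert-butyldimethylsilyl)oxy]-6-methylhept-5-en-2-yl]-4-[(triethylsilyl)oxy]hept-6-enoic acid | C=CC[C@@H](O[Si](CC)(CC)CC)[C@@H](CC(=O)O)[C@H](C)C[C@H](C=C(C)C)O[Si](C)(C)C(C)(C)C
F4 | step 7 | Se-phenyl (3S,4R)-3-[(2R,4R)-4-[(tert-butyldimethylsilyl)oxy]-6-methylhept-5-en-2-yl]-4-[(triethylsilyl)oxy]hept-6-eneselenoate | C=CC[C@@H](O[Si](CC)(CC)CC)[C@@H](CC(=O)[Se]c1ccccc1)[C@H](C)C[C@H](C=C(C)C)O[Si](C)(C)C(C)(C)C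
F5 | step 7 | (2S,4R,5S)-5-[(2R,4R)-4-[(tert-butyldimethylsilyl)oxy]-6-methylhept-5-en-2-yl]-2-methyl-4-[(triethylsilyl)oxy]cyclohexan-1-one | CC[Si](CC)(CC)O[C@@H]1C[C@H](C)C(=O)C[C@H]1[C@H](C)C[C@H](C=C(C)C)O[Si](C)(C)C(C)(C)C
F6 | step 6 | tert-butyl (3S,4R,6R)-3-(but-3-enoyl)-6-[(tert-butyldimethylsilyl)oxy]-4,8-dimethylnon-7-enoate | C=CCC(=O)[C@@H](CC(=O)OC(C)(C)C)[C@H](C)C[C@H](C=C(C)C)O[Si](C)(C)C(C)(C)C
F7 | step 9 | (1R,2S,5S)-2-[(2R,4R)-4-[(tert-butyldimethylsilyl)oxy]-6-methylhept-5-en-2-yl]-5-methyl-4-oxocyclohexyl 2-[bis(2,2,2-trifluoroethoxy)phosphoryl]propanoate (both epimers at the phosphonate carbon) | CC(C(=O)O[C@@H]1C[C@H](C)C(=O)C[C@H]1[C@H](C)C[C@H](C=C(C)C)O[Si](C)(C)C(C)(C)C)P(=O)(OCC(F)(F)F)OCC(F)(F)F
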